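**Plan**
1. Locants: ring A is C1 (OMe), C2 (OH), C3 (O-aryl), C4–C6 (Br). Ring B is the 2,4-dibromophenyl group.
2. Retrosynthetic cuts, in order: the three C–Br bonds at C4, C5 and C6; the aromaticity of ring A (four hydrogens put back, C2–OH becoming C2=O); the ether bond O–C3; last, the C3–Br bond of the resulting α-bromo ketone.
3. Enabling feature: C2 lies between C1–OMe and C3–O-aryl, so ring A is a masked 2,6-dioxygenated cyclohexanone with C2 as the carbonyl carbon. Its α-carbon C3 can take up a phenoxide by SN2, which avoids an aryl–O coupling at a position flanked on both sides.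
4. Forward: neither ring is built. Ring A enters as the carbocycle of 2-methoxycyclohexanone and ring B as 2,4-dibromophenol. C3 is brominated (steps 1–2), the rings are joined through O–C3 (step 3), and ring A is aromatised (step 4) and tribrominated (step 5).
5. Stereochemistry: the target has no stereocentre. The sp3 centres at C1 and C3 of the intermediates are left uncontrolled and disappear in step 4.

Key step: step 3

Remark: the starting ketone is used as the racemate and all sp3-containing intermediates are carried as racemic (diastereomer) mixtures, so their SMILES bear no stereodescriptors.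

**Step 1**
Reactants: 1 2-methoxycyclohexanone
Product: 3 [(6-methoxycyclohex-1-en-1-yl)oxy]trimethylsilane, via lithium enolate 2 (not isolated)
Conditions: LiN(i-Pr)2 (commercial solution, 1.1 equiv), THF, −78 °C; then Me3SiCl, −78 → 0 °C; cold aq NaHCO3 work-up
Reagents that add atoms: chlorotrimethylsilane (Me3SiCl), C[Si](C)(C)Cl
Why: Kinetic enolate formation with a hindered lithium amide removes a proton from the open CH2 rather than from the crowded methoxy-bearing CH (whose developing carbanion is also opposed by the oxygen lone pairs), and O-silylation fixes this regiochemistry as the silyl enol ether; no stereocentre is created.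

**Step 2**
Reactants: 3 [(6-methoxycyclohex-1-en-1-yl)oxy]trimethylsilane
Product: 4 2-bromo-6-methoxycyclohexanone (racemic diastereomer mixture)
Conditions: NBS (1.05 equiv), THF, −78 → 0 °C; aq NaHCO3 work-up; used without delay
Reagents that add atoms: N-bromosuccinimide (NBS), O=C1CCC(=O)N1Br
Why: Electrophilic α-bromination of a silyl enol ether puts bromine only on the nucleophilic enol carbon, the one remote from the methoxy group, under nearly neutral conditions; the new C–Br centre forms without control, which is harmless because it is inverted in step 3 and erased in step 4.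

**Step 3**
Reactants: 4 2-bromo-6-methoxycyclohexanone; 5 2,4-dibromophenol
Product: 7 2-(2,4-dibromophenoxy)-6-methoxycyclohexanone (racemic diastereomer mixture), via potassium 2,4-dibromophenoxide 6 (not isolated)
Conditions: K2CO3 (1.5 equiv), acetone, 0 °C → rt (40 °C if slow)
Reagents that add atoms: none
Why: Carbonate converts phenol 5, acidified by its two bromines, into phenoxide 6, whose oxygen attacks the bromine-bearing α-carbon of 4 from the rear of the C–Br bond in one SN2 event, a Williamson ether synthesis on an α-halo ketone that forms the O–C3 bond of the future ring A. The closest known reaction type is the O-alkylation of phenols with 2-chloro- or 2-bromocyclohexanone under K2CO3 in acetone, the usual entry to 2-aryloxycyclohexanones. The rate gain comes from overlap of the σ* orbital of the preferentially axial C–Br bond with the carbonyl π* orbital, which lets a secondary ring carbon react near room temperature. No ring closes; the new C–O centre arises with inversion, but it and the methoxy centre can epimerise through the enol and both are erased in step 4, so no control element is needed. Substitution has to outrun Favorskii contraction, cine substitution through the enolate on the methoxy side and E2 loss of HBr; a weakly basic nucleophile (conjugate acid pKa near 8), a heterogeneous carbonate that keeps enolate concentration low, and the absence of alkoxide or hydroxide secure this. O- rather than C-alkylation is expected from the electron-poor, largely blocked ring of 6 in a polar aprotic medium, and since no transition metal is present the two C–Br bonds of ring B stay untouched.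

**Step 4**
Reactants: 7 2-(2,4-dibromophenoxy)-6-methoxycyclohexanone
Product: 10 2-(2,4-dibromophenoxy)-6-methoxyphenol, via enone 8 (not isolated), via cyclohexadienone 9 (not isolated)
Conditions: I2 (20 mol %), DMSO, 90 °C; aq Na2S2O3 work-up
Reagents that add atoms: none
Why: Iodine-catalysed oxidative aromatisation of a cyclohexanone in DMSO proceeds by enolisation, α-iodination and loss of HI at one and then the other oxygen-bearing α-carbon (7 → 8 → 9), after which dienone 9 tautomerises to the phenol and DMSO re-oxidises HI to I2; the sequence is known for cyclohexanones with an α-heteroatom substituent, uses no metal that could insert into the C–Br bonds of ring B, and removes both stereocentres.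

**Step 5**
Reactants: 10 2-(2,4-dibromophenoxy)-6-methoxyphenol
Product: 13 3,4,5-tribromo-2-(2,4-dibromophenoxy)-6-methoxyphenol (target), via monobromophenol 11 (not isolated), via dibromophenol 12 (not isolated)
Conditions: Br2 (3.3 equiv), glacial AcOH, rt → 50 °C, dark; aq NaHSO3 work-up
Reagents that add atoms: bromine, BrBr
Why: Exhaustive electrophilic aromatic bromination works because each open position of ring A is ortho or para to an oxygen donor (C5 para to OH, C4 para to OMe and ortho to O-aryl, C6 ortho to OMe and para to O-aryl), as in the known tribromination of pyrogallol and its ethers, whereas the one accessible site of ring B, ortho to the ether oxygen, is meta to two bromines and should not react without a Lewis acid.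

**Compound list**
1 | 2-methoxycyclohexanone (racemic) | COC1CCCCC1=O | starting material
2 | lithium 6-methoxycyclohex-1-en-1-olate | [Li+].COC1CCCC=C1[O-] | intermediate
3 | [(6-methoxycyclohex-1-en-1-yl)oxy]trimethylsilane | COC1CCCC=C1O[Si](C)(C)C | intermediate
4 | 2-bromo-6-methoxycyclohexanone (racemic diastereomer mixture) | COC1CCCC(Br)C1=O | intermediate
5 | 2,4-dibromophenol | Oc1ccc(Br)cc1Br | starting material
6 | potassium 2,4-dibromophenoxide | [K+].[O-]c1ccc(Br)cc1Br | intermediate
7 | 2-(2,4-dibromophenoxy)-6-methoxycyclohexanone (racemic diastereomer mixture) | COC1CCCC(Oc2ccc(Br)cc2Br)C1=O | intermediate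
8 | 2-(2,4-dibromophenoxy)-6-methoxycyclohex-2-en-1-one (racemic) | COC1CCC=C(Oc2ccc(Br)cc2Br)C1=O | intermediate
9 | 2-(2,4-dibromophenoxy)-6-methoxycyclohexa-2,5-dien-1-one | COC1=CCC=C(Oc2ccc(Br)cc2Br)C1=O | intermediate
10 | 2-(2,4-dibromophenoxy)-6-methoxyphenol | COc1cccc(Oc2ccc(Br)cc2Br)c1O | intermediate
11 | 4-bromo-2-(2,4-dibromophenoxy)-6-methoxyphenol | COc1cc(Br)cc(Oc2ccc(Br)cc2Br)c1O | intermediate
12 | 3,4-dibromo-2-(2,4-dibromophenoxy)-6-methoxyphenol | COc1cc(Br)c(Br)c(Oc2ccc(Br)cc2Br)c1O | intermediate
13 | 3,4,5-tribromo-2-(2,4-dibromophenoxy)-6-methoxyphenol | COc1c(O)c(Oc2ccc(Br)cc2Br)c(Br)c(Br)c1Br | target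

Total step count: 5. Longest linear sequence: 5 (1 → 3 → 4 → 7 → 10 → 13).

**Steps most likely to fail**

a) The aromatisation (step 4).
- What may go wrong: ionisation at the transiently iodinated, oxygen-bearing α-carbon followed by hydrolytic loss of the aryloxy or methoxy group.
- The reaction may also stall after the first dehydrogenation, or nuclear iodination of the fresh phenol may drain the catalyst.
- The fallback sets out from 7 and returns at 10. It replaces halogen chemistry by two selenoxide syn eliminations, which pass through no cationic centre.
- Deprotonation of 7 with LiN(SiMe3)2 (THF, −78 °C) and trapping with PhSeCl should give 2-(2,4-dibromophenoxy)-6-methoxy-2-(phenylselanyl)cyclohexanone F1.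
- A second round with the same reagents can engage only the one α-hydrogen left and should give 2-(2,4-dibromophenoxy)-6-methoxy-2,6-bis(phenylselanyl)cyclohexanone F2.
- mCPBA (2 equiv, CH2Cl2, −78 °C) should give 2-(2,4-dibromophenoxy)-6-methoxy-2,6-bis(phenylseleninyl)cyclohexanone F3.
- On warming with i-Pr2NH as scavenger, F3 can eliminate only toward the ring CH2 groups. This leads to dienone 9, which tautomerises to 10.

b) The ether formation (step 3).
- What may go wrong: base-induced enolisation on the methoxy side followed by Favorskii ring contraction or cine substitution, E2 loss of HBr, or halophilic attack of the phenoxide on bromine.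
- The fallback sets out from 3 (together with 5) and returns at 7. It keeps the same O–C3 bond and the same SN2 geometry at the α-carbon, but changes the leaving group so that no base is present.
- Rubottom oxidation of 3 (mCPBA, NaHCO3, CH2Cl2, 0 °C) should give 2-methoxy-6-[(trimethylsilyl)oxy]cyclohexanone F4.
- Aqueous citric acid in THF should free 2-hydroxy-6-methoxycyclohexanone F5.
- A Mitsunobu reaction of F5 with the acidic phenol 5 (PPh3, DIAD, toluene, 0 °C → rt) should displace the oxyphosphonium group and give 7.

c) The tribromination (step 5).
- What may go wrong: a slow third substitution on the already dibrominated ring. This leaves time for ipso attack para to the free hydroxyl with oxidation to quinone-type material, and for attack at the free ortho position of ring B.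
- The fallback sets out from 10 and returns at 13. It stages the halogenation around a protecting group.
- NBS (1 equiv, MeCN, 0 °C) should give 11, isolated this time, while the hydroxyl still directs to C5.
- Ac2O and pyridine should then give 4-bromo-2-(2,4-dibromophenoxy)-6-methoxyphenyl acetate F6, which can no longer form a dienone.
- Br2 (2.5 equiv, AcOH, 50 °C) should fill C4 and C6, both still activated by OMe and O-aryl, to give 3,4,5-tribromo-2-(2,4-dibromophenoxy)-6-methoxyphenyl acetate F7.
- K2CO3 in MeOH should release 13.

**Further compounds**
F1 | step 4 | 2-(2,4-dibromophenoxy)-6-methoxy-2-(phenylselanyl)cyclohexanone | COC1CCCC(Oc2ccc(Br)cc2Br)([Se]c2ccccc2)C1=O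
F2 | step 4 | 2-(2,4-dibromophenoxy)-6-methoxy-2,6-bis(phenylselanyl)cyclohexanone | COC1([Se]c2ccccc2)CCCC(Oc2ccc(Br)cc2Br)([Se]c2ccccc2)C1=O
F3 | step 4 | 2-(2,4-dibromophenoxy)-6-methoxy-2,6-bis(phenylseleninyl)cyclohexanone | COC1([Se](=O)c2ccccc2)CCCC(Oc2ccc(Br)cc2Br)([Se](=O)c2ccccc2)C1=O
F4 | step 3 | 2-methoxy-6-[(trimethylsilyl)oxy]cyclohexanone | COC1CCCC(O[Si](C)(C)C)C1=O
F5 | step 3 | 2-hydroxy-6-methoxycyclohexanone | COC1CCCC(O)C1=O
F6 | step 5 | 4-bromo-2-(2,4-dibromophenoxy)-6-methoxyphenyl acetate | COc1cc(Br)cc(Oc2ccc(Br)cc2Br)c1OC(C)=O
F7 | step 5 | 3,4,5-tribromo-2-(2,4-dibromophenoxy)-6-methoxyphenyl acetate | COc1c(OC(C)=O)c(Oc2ccc(Br)cc2Br)c(Br)c(Br)c1Br
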